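**Plan**
- Retrosynthesis: the indole is first taken back to its cis-3a,7a-dihydro form, then the carbocycle is cut at C3a–C4 and C7–C7a. This releases 4-(1H-pyrrol-3-yl)pyrimidin-2-amine and 3,4-dibromothiophene 1,1-dioxide. The pyrimidine is then cut at both C–N bonds to guanidine, and the pyrrole into TosMIC and methyl vinyl ketone.
- Enabling feature: the benzo ring carries Br only on C5 and C6 and H on C4 and C7. It is therefore a C4–C5(Br)–C6(Br)–C7 unit laid across the C3a–C7a bond. That unit is the diene of the sulfone, and C3a–C7a is the unsubstituted C4–C5 bond of a 3-substituted pyrrole.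
- Forward order of rings: pyrrole (van Leusen), then pyrimidine (enaminone plus guanidine), then the benzene ring last by [4+2] cycloaddition with SO2 loss, followed by dehydrogenation.
- Stereochemistry: the target has none. The two transient centres C3a and C7a arise cis (racemic) from suprafacial cycloaddition and are erased on aromatisation.

Key step: step 5

Assumption: the sulfone-bridged cycloadduct of the key step is drawn as its endo isomer, a choice without consequence because its bridgehead centres leave with SO2 and only the cis ring fusion is passed on. Chiral intermediates are racemic and each SMILES shows one enantiomer.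

**Route**

Step 1
Reactants: 1 tosylmethyl isocyanide (TosMIC); 2 methyl vinyl ketone (but-3-en-2-one)
Product: 3 3-acetylpyrrole [1-(1H-pyrrol-3-yl)ethan-1-one]
Conditions: NaH, Et2O/DMSO, 0 °C to rt
Reagents that add atoms: none
Why: Van Leusen pyrrole synthesis, in which the TosMIC anion adds to the enone in Michael fashion, the enolate carbon closes onto the isocyanide carbon, and loss of sulfinate with tautomerisation gives the 3-acyl-1H-pyrrole unsubstituted at C2, C4 and C5.

Step 2
Reactants: 3 3-acetylpyrrole
Product: 4 (E)-3-(dimethylamino)-1-(1H-pyrrol-3-yl)prop-2-en-1-one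
Conditions: t-BuOCH(NMe2)2 (2–3 equiv), DMF, 80 °C
Reagents that add atoms: tert-butoxybis(dimethylamino)methane, CN(C)C(OC(C)(C)C)N(C)C
Why: Enaminone formation by aminomethylenation of a methyl ketone with a formamide aminal ester, which ionises to tert-butoxide and a formamidinium ion that condense at the acetyl CH3 and which, having no O-methyl group, cannot methylate the pyrrole nitrogen as DMF dimethyl acetal might.

Step 3
Reactants: 4 (E)-3-(dimethylamino)-1-(1H-pyrrol-3-yl)prop-2-en-1-one; 5 guanidine hydrochloride
Product: 6 4-(1H-pyrrol-3-yl)pyrimidin-2-amine
Conditions: K2CO3, 2-methoxyethanol, 120 °C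
Reagents that add atoms: none
Why: Classical pyrimidine cyclocondensation of an enaminone with guanidine, in which addition–elimination at the β-carbon expels dimethylamine and the second guanidine nitrogen closes onto the ketone with loss of water while the pyrrole N–H stays untouched.

Step 4
Reactants: 7 3,4-dibromothiophene
Product: 9 3,4-dibromothiophene 1,1-dioxide, via 3,4-dibromothiophene 1-oxide 8 (not isolated)
Conditions: dimethyldioxirane (ca. 3 equiv, acetone solution), 0 °C to rt, dark; evaporation below rt
Reagents that add atoms: dimethyldioxirane, CC1(C)OO1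
Why: Oxidation of a thiophene to its 1,1-dioxide by electrophilic oxygen transfer to sulfur, where the non-aromatic monoxide 8 should be oxidised faster than the thiophene and so should not accumulate, and the neutral volatile by-product allows isolation of the sensitive sulfone by evaporation alone.

Step 5
Reactants: 6 4-(1H-pyrrol-3-yl)pyrimidin-2-amine; 9 3,4-dibromothiophene 1,1-dioxide
Product: 11 racemic cis-4-(5,6-dibromo-3a,7a-dihydro-1H-indol-3-yl)pyrimidin-2-amine, via endo sulfone-bridged cycloadduct 10 (not isolated)
Conditions: 9 (1.5 equiv, in portions), 1,4-dioxane, 100 °C, argon; then concentration, crude 11 taken on directly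
Reagents that add atoms: none
Why: Proposed new method: the low-lying LUMO of the non-aromatic, bromine-substituted sulfone diene should match the HOMO of the pyrrole, whose largest coefficient lies at C5, so that an inverse-electron-demand [4+2] cycloaddition (concerted but asynchronous, or stepwise through attack of pyrrole C5 on a sulfone α-carbon and 6-exo-trig collapse of the sulfonyl-stabilised allyl anion onto C4 of the 2H-pyrrolium ion) joins the diene termini to pyrrole C4 and C5, after which cheletropic loss of SO2 from bridged adduct 10 leaves the cyclohexadiene of 11. The closest known reaction type is the cycloaddition of halogenated thiophene 1,1-dioxides with electron-rich alkenes and enamines followed by SO2 extrusion, here extended to a pyrrole double bond. The six-membered carbocycle is the only ring closed, by intermolecular [4+2] cycloaddition that forms C3a–C4 and C7–C7a. The two new stereocentres C3a and C7a are set cis by suprafacial addition to two adjacent pyrrole carbons (a five-six fusion made this way cannot be trans), as a racemate, and both vanish in step 6. Site selectivity between the two pyrrole double bonds is required and is secured by the pyrimidinyl group at C3, which drains C2=C3 electronically as part of a vinylogous amidine and shields it sterically, leaving the unsubstituted C4=C5 bond as the electron-rich one, while the mirror symmetry of the diene makes the orientation of addition irrelevant and puts Br on C5 and C6 only. The exocyclic amine, a weakly nucleophilic amidine-type nitrogen, and the pyrrole N–H are expected to add to the sulfone more slowly than carbon does.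

Step 6
Reactants: 11 racemic cis-4-(5,6-dibromo-3a,7a-dihydro-1H-indol-3-yl)pyrimidin-2-amine
Product: 12 Meridianin F [4-(5,6-dibromo-1H-indol-3-yl)pyrimidin-2-amine]
Conditions: DDQ (1.1 equiv), THF, 0 °C to rt
Reagents that add atoms: none
Why: Quinone dehydrogenation of a dihydroarene, in which hydride abstraction from C7a (allylic and α to nitrogen) and loss of the C3a proton are driven by formation of the aromatic indole and remove both stereocentres.

**Compound list**

1 | tosylmethyl isocyanide (TosMIC) | [C-]#[N+]CS(=O)(=O)c1ccc(C)cc1 | starting material
2 | methyl vinyl ketone (but-3-en-2-one) | CC(=O)C=C | starting material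
3 | 3-acetylpyrrole, 1-(1H-pyrrol-3-yl)ethan-1-one | CC(=O)c1cc[nH]c1 | intermediate
4 | (E)-3-(dimethylamino)-1-(1H-pyrrol-3-yl)prop-2-en-1-one | CN(C)/C=C/C(=O)c1cc[nH]c1 | intermediate
5 | guanidine hydrochloride | Cl.NC(N)=N | starting material
6 | 4-(1H-pyrrol-3-yl)pyrimidin-2-amine | Nc1nccc(-c2cc[nH]c2)n1 | intermediate
7 | 3,4-dibromothiophene | Brc1cscc1Br | starting material
8 | 3,4-dibromothiophene 1-oxide | O=S1C=C(Br)C(Br)=C1 | intermediate (not isolated)
9 | 3,4-dibromothiophene 1,1-dioxide | O=S1(=O)C=C(Br)C(Br)=C1 | intermediate
10 | endo sulfone-bridged cycloadduct, racemic 5-(2-aminopyrimidin-4-yl)-8,9-dibromo-10-thia-3-azatricyclo[5.2.1.0(2,6)]deca-4,8-diene 10,10-dioxide; pyrroline ring anti to the SO2 bridge, ring-fusion hydrogens cis | N1C=C(c2ccnc(N)n2)[C@H]2[C@@H]1[C@H]1C(Br)=C(Br)[C@@H]2S1(=O)=O | intermediate (not isolated)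
11 | racemic cis-4-(5,6-dibromo-3a,7a-dihydro-1H-indol-3-yl)pyrimidin-2-amine (3aS*,7aR*; ring-fusion hydrogens on the same face) | N1C=C(c2ccnc(N)n2)[C@@H]2C=C(Br)C(Br)=C[C@H]12 | intermediate
12 | Meridianin F, 4-(5,6-dibromo-1H-indol-3-yl)pyrimidin-2-amine | Nc1nccc(-c2c[nH]c3cc(Br)c(Br)cc23)n1 | target

**Step count and risks**

Total: 6 steps. Longest linear sequence: 5 steps (steps 1, 2, 3, 5, 6); step 4 is a one-step branch.

Steps most likely to fail:

Step 5 (the proposed new method, listed first). Several processes could defeat it:
- The acceptor-substituted pyrrole may react too slowly, so that self-cycloaddition of the sulfone with SO2 loss takes over.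
- The exocyclic amine may add to the sulfone in conjugate fashion.
- The pyrrole may re-aromatise after the first C–C bond, stopping at an open Michael-type adduct instead of closing the ring.
- The dihydroindole may open by cleavage of the C7a–N bond on heating, aromatising the carbocycle.

The fallback uses only established reaction types. It sets out from guanidine hydrochloride 5 and comes back to the route at Meridianin F 12, with the indole nucleus bought instead of built. Purchased 5,6-dibromo-1H-indole F1 is acetylated at C3 by Friedel–Crafts acylation (AcCl, Et2AlCl, CH2Cl2, 0 °C) to 1-(5,6-dibromo-1H-indol-3-yl)ethan-1-one F2. N-Sulfonylation (TsCl, NaH, THF) gives 1-(5,6-dibromo-1-tosyl-1H-indol-3-yl)ethan-1-one F3. Condensation with DMF dimethyl acetal (DMF, 110 °C) gives (E)-1-(5,6-dibromo-1-tosyl-1H-indol-3-yl)-3-(dimethylamino)prop-2-en-1-one F4. Cyclocondensation of F4 with 5 (K2CO3, 2-methoxyethanol, reflux) should build the aminopyrimidine and cleave the N-tosyl group in the same operation, giving 12.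

Step 4. Slow first oxidation of the electron-poor thiophene may let the monoxide 8 linger and dimerise by [4+2] cycloaddition. The dioxide, which has no α-substituents, may also dimerise with SO2 loss during concentration.

The fallback sets out from 3,4-dibromothiophene 7 and comes back at sulfone 9, using α-silyl groups as removable blocking groups. Double α-lithiation with in situ silylation (LiN(i-Pr)2, Me3SiCl, THF, −78 °C) should give 3,4-dibromo-2,5-bis(trimethylsilyl)thiophene F5. Its sulfur is more electron-rich and its α-positions are shielded. Oxidation with mCPBA (CH2Cl2, rt) should then give the storable 3,4-dibromo-2,5-bis(trimethylsilyl)thiophene 1,1-dioxide F6. Protodesilylation of both α-silyl vinyl sulfone units with buffered fluoride (Bu4NF, AcOH, THF, −20 °C) just before use would release 9 in solution for step 5.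

Step 2. The basic reagent deprotonates the pyrrole N–H first. The resulting pyrrolide is a vinylogous amide anion whose acetyl group may resist enolisation, so the condensation may stall, or the nitrogen may be aminomethylenated instead.

The fallback sets out from 3-acetylpyrrole 3 and comes back at pyrrolylpyrimidine 6, changing the protecting-group approach. N-Sulfonylation (TsCl, NaH, THF) gives 1-(1-tosyl-1H-pyrrol-3-yl)ethan-1-one F7, whose acetyl group behaves as an ordinary aryl ketone and whose nitrogen can no longer be alkylated. DMF dimethyl acetal (110 °C) gives (E)-3-(dimethylamino)-1-(1-tosyl-1H-pyrrol-3-yl)prop-2-en-1-one F8. Treatment of F8 with guanidine hydrochloride 5 (K2CO3, 2-methoxyethanol, reflux) should form the pyrimidine and remove the tosyl group in one operation, giving 6.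

**Further compounds**

F1 | step 5 | 5,6-dibromo-1H-indole (purchased) | Brc1cc2cc[nH]c2cc1Br
F2 | step 5 | 1-(5,6-dibromo-1H-indol-3-yl)ethan-1-one | CC(=O)c1c[nH]c2cc(Br)c(Br)cc12
F3 | step 5 | 1-(5,6-dibromo-1-tosyl-1H-indol-3-yl)ethan-1-one | CC(=O)c1cn(S(=O)(=O)c2ccc(C)cc2)c2cc(Br)c(Br)cc12
F4 | step 5 | (E)-1-(5,6-dibromo-1-tosyl-1H-indol-3-yl)-3-(dimethylamino)prop-2-en-1-one | CN(C)/C=C/C(=O)c1cn(S(=O)(=O)c2ccc(C)cc2)c2cc(Br)c(Br)cc12
F5 | step 4 | 3,4-dibromo-2,5-bis(trimethylsilyl)thiophene | C[Si](C)(C)c1sc([Si](C)(C)C)c(Br)c1Br
F6 | step 4 | 3,4-dibromo-2,5-bis(trimethylsilyl)thiophene 1,1-dioxide | C[Si](C)(C)C1=C(Br)C(Br)=C([Si](C)(C)C)S1(=O)=O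
F7 | step 2 | 1-(1-tosyl-1H-pyrrol-3-yl)ethan-1-one | CC(=O)c1ccn(S(=O)(=O)c2ccc(C)cc2)c1
F8 | step 2 | (E)-3-(dimethylamino)-1-(1-tosyl-1H-pyrrol-3-yl)prop-2-en-1-one | CN(C)/C=C/C(=O)c1ccn(S(=O)(=O)c2ccc(C)cc2)c1
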